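## Plan

- Retrosynthesis: the C6–O bond is cut first (acetate delivered from a C7 enol acetate), then ring D at C9–C11 and C13–C14 together (back to methyl vinyl ketone and a tricycle carrying a carboxyl group on C9), then the cyclobutane at C8–C15 and C9–C14 (enone [2+2]), back to 7-oxodrim-8-en-11-oic acid from (+)-sclareolide.
- Forward ring order: rings A/B (decalin of sclareolide), then ring C (cyclobutane, carried as its 14,15-dichloride), then ring D (cyclopentanol, one-flask SmI2 cascade), then the C6 acetate.
- Enabling feature: C9 is the ring-fusion carbon of the four-membered ring between two quaternary carbons (C8, C10), so it is approached as a tertiary radical. Its ring neighbour C14 becomes one end of a strained cyclobutene once the two chlorines leave, in 5-exo range of a ketyl at C13 on the new C9 side chain. Helpers: CO2H (traceless radical handle), vicinal dichloride (masked cyclobutene), enol acetate (mask for the C7 ketone and source of the C6 acetate).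
- Stereochemistry: C5 and C10 come from sclareolide; C8 and C9 from α-face photocycloaddition and the cis 6/4 fusion; C14 from the cis 5/4 fusion; C13 from the anti ketyl–olefin transition state; C6 from acetoxy migration with inversion.

Key step: step 9

Assumption: the chloro epimers at C14/C15 in 9, 10, 11 and 13 and the C11 epimers of 2 and 3 are carried as mixtures, because these centres are erased later; labdane numbering is used for the target (C14/C15 = cyclobutane CH/CH2, C16 = methyl on C13, C17 = methyl on C8).

## Route

Step 1
Reactants: 1 (+)-sclareolide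
Product: 2 11-hydroxysclareolide
Conditions: KN(SiMe3)2, THF, −78 °C; then 2-(phenylsulfonyl)-3-phenyloxaziridine; aq. NH4Cl
Reagents that add atoms: 2-(phenylsulfonyl)-3-phenyloxaziridine O=S(=O)(c1ccccc1)N1OC1c1ccccc1
Why: Enolate oxidation (α-hydroxylation of the lactone enolate by an N-sulfonyloxaziridine) should install the oxygen at the lactone α-carbon; the new centre is of no consequence because it is cleaved in step 3.

Step 2
Reactants: 2 11-hydroxysclareolide
Product: 3 13,14,15,16-tetranorlabdane-8α,11,12-triol
Conditions: LiAlH4, THF, 0 °C → reflux
Reagents that add atoms: none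
Why: Hydride reduction of the lactone should open it to the tertiary alcohol and a terminal 1,2-diol without touching any stereocentre.

Step 3
Reactants: 3 13,14,15,16-tetranorlabdane-8α,11,12-triol
Product: 5 drim-8-en-11-al, via 8α-hydroxydriman-11-al 4 (not isolated)
Conditions: NaIO4, THF/H2O, rt; then p-TsOH·H2O (cat.), toluene, 80 °C
Reagents that add atoms: none
Why: Periodate glycol cleavage should give the β-hydroxy aldehyde, and acid-catalysed dehydration should then settle on the conjugated tetrasubstituted enal, which erases C8 and C9 as intended.

Step 4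
Reactants: 5 drim-8-en-11-al
Product: 6 drim-8-en-11-oic acid
Conditions: NaClO2, NaH2PO4, 2-methyl-2-butene, t-BuOH/H2O, rt
Reagents that add atoms: sodium chlorite [Na+].[O-]Cl=O
Why: Pinnick oxidation should convert the hindered enal to the acid without affecting the tetrasubstituted double bond.

Step 5
Reactants: 6 drim-8-en-11-oic acid
Product: 7 7-oxodrim-8-en-11-oic acid
Conditions: CrO3, 3,5-dimethylpyrazole, CH2Cl2, −20 °C
Reagents that add atoms: chromium trioxide O=[Cr](=O)=O
Why: Chromium-mediated allylic oxidation should attack C7, the only allylic methylene, as is usual for drim-8-ene carbonyl compounds, and give the enone chromophore.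

Step 6
Reactants: 7 7-oxodrim-8-en-11-oic acid; 8 (Z)-1,2-dichloroethylene
Product: 9 dichlorocyclobutane keto acid
Conditions: hν (medium-pressure Hg lamp, Pyrex, λ > 300 nm), 8 (20 equiv), CH2Cl2, −20 °C
Reagents that add atoms: none
Why: In this triplet enone–alkene [2+2] photocycloaddition the alkene should add to the α-face of C8=C9, opposite the axial C10 methyl group, and close cis to ring B, which sets the quaternary centres C8 and C9; the two chlorine-bearing centres form as a mixture.

Step 7
Reactants: 9 dichlorocyclobutane keto acid
Product: 10 Δ6-enol acetate acid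
Conditions: KN(SiMe3)2 (2.2 equiv), THF, −78 °C; Ac2O (1.1 equiv); cold dilute HCl work-up
Reagents that add atoms: acetic anhydride CC(=O)OC(C)=O
Why: Kinetic enolate O-acetylation should give the enol acetate, since C8 is quaternary and only C6 can be deprotonated, and the carboxylate is recovered as the acid on work-up.

Step 8
Reactants: 10 Δ6-enol acetate acid
Product: 11 N-phthalimidoyl ester of 10
Conditions: N-hydroxyphthalimide, N,N'-diisopropylcarbodiimide, DMAP (cat.), CH2Cl2, rt
Reagents that add atoms: N-hydroxyphthalimide O=C1c2ccccc2C(=O)N1O
Why: Carbodiimide (Steglich-type) esterification should convert the hindered tertiary acid into the redox-active ester.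

Step 9
Reactants: 11 N-phthalimidoyl ester of 10; 12 methyl vinyl ketone
Product: 15 tetracyclic hydroxy enol acetate, via dichloro ketone 13 (not isolated), via cyclobutene ketone 14 (not isolated)
Conditions: SmI2 (2.5 equiv, slow addition), 12 (3 equiv), THF, −78 → −40 °C; then t-BuOH (5 equiv), HMPA (24 equiv), SmI2 (8 equiv), −40 °C → rt; aq. NH4Cl
Reagents that add atoms: none
Why: Proposed new method: electron transfer from SmI2 to the phthalimide of 11 should cleave the N–O bond and expel CO2 to give the C9 cyclobutyl radical, which stays unconjugated because ring-C unsaturation is still masked as the dichloride and which should add to the unhindered terminus of 12; the α-keto radical is then reduced to a samarium enolate and protonated to 13, and with HMPA the same reductant should eliminate the two chlorines to cyclobutene 14 and turn the methyl ketone into a ketyl that attacks C14. The closest known reaction types are the reductive decarboxylative Giese addition of N-(acyloxy)phthalimides (zinc/nickel or photoredox), the SmI2 reduction of vicinal dihalides to alkenes and the SmI2/HMPA ketyl–olefin cyclisation, so only their union under one reductant is new. Ring D is the only ring closed, by a 5-exo-trig radical closure onto the strained cyclobutene. At C9 the new bond must form on the β-face because the four-membered ring stays cis-fused to ring B, at C14 ring D can only be cis-fused to the cyclobutane, and at C13 the bulky O–samarium(HMPA) group should turn away from the cyclobutane and anti to the developing C15 radical, which places the methyl group syn and the hydroxyl anti to C15. The step needs the ester to be reduced before ketone and chloride, radical addition to outrun radical reduction, and attack at C9 and not C15; these are secured by withholding HMPA until the conjugate addition is over, by excess enone at low SmI2 concentration, and by the dichloride mask. The enol acetate keeps C7 from forming a ketyl next to the four-membered ring.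

Step 10
Reactants: 15 tetracyclic hydroxy enol acetate
Product: 17 target CNP0330581.1, via epoxy acetate 16 (not isolated)
Conditions: dimethyldioxirane, acetone, 0 °C; evaporate; then toluene, sealed tube, 140 °C
Reagents that add atoms: dimethyldioxirane CC1(C)OO1
Why: Epoxidation of the enol acetate from the less hindered α-face, then thermal acyloxy-epoxide rearrangement in which the acetoxy group migrates from C7 to the β-face of C6 with inversion as the epoxide opens to the C7 ketone, should give the axial 6β-acetate with no acid or base present to epimerise it.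

## Compound list

1 | (+)-sclareolide | C1C[C@@]3(C)OC(=O)C[C@@H]3[C@@]2(C)CCCC(C)(C)[C@H]12 | starting material
2 | 11-hydroxysclareolide (C11 epimers) | C1C[C@@]3(C)OC(=O)C(O)[C@@H]3[C@@]2(C)CCCC(C)(C)[C@H]12 | intermediate
3 | 13,14,15,16-tetranorlabdane-8α,11,12-triol (C11 epimers) | C1C[C@@](C)(O)[C@H](C(O)CO)[C@@]2(C)CCCC(C)(C)[C@H]12 | intermediate
4 | 8α-hydroxydriman-11-al (not isolated) | C1C[C@@](C)(O)[C@H](C=O)[C@@]2(C)CCCC(C)(C)[C@H]12 | intermediate
5 | drim-8-en-11-al | C1CC(C)=C(C=O)[C@@]2(C)CCCC(C)(C)[C@H]12 | intermediate
6 | drim-8-en-11-oic acid | C1CC(C)=C(C(=O)O)[C@@]2(C)CCCC(C)(C)[C@H]12 | intermediate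
7 | 7-oxodrim-8-en-11-oic acid | C1C(=O)C(C)=C(C(=O)O)[C@@]2(C)CCCC(C)(C)[C@H]12 | intermediate
8 | (Z)-1,2-dichloroethylene | Cl/C=C\Cl | starting material
9 | dichlorocyclobutane keto acid: 7-oxodriman-11-oic acid with a 1,2-dichloroethano bridge cis-fused on the α-face between C8 and C9 (chloro epimers) | C1C(=O)[C@@]3(C)C(Cl)C(Cl)[C@@]3(C(=O)O)[C@@]2(C)CCCC(C)(C)[C@H]12 | intermediate
10 | Δ6-enol acetate acid: 7-acetoxy-6-ene derived from 9 | C1=C(OC(C)=O)[C@@]3(C)C(Cl)C(Cl)[C@@]3(C(=O)O)[C@@]2(C)CCCC(C)(C)[C@H]12 | intermediate
11 | N-phthalimidoyl (1,3-dioxoisoindolin-2-yl) ester of 10 | C1=C(OC(C)=O)[C@@]3(C)C(Cl)C(Cl)[C@@]3(C(=O)ON4C(=O)c5ccccc5C4=O)[C@@]2(C)CCCC(C)(C)[C@H]12 | intermediate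
12 | methyl vinyl ketone | CC(=O)C=C | starting material
13 | dichloro ketone: 11 with the C9 ester group replaced by a 9β-(3-oxobutyl) chain (not isolated) | C1=C(OC(C)=O)[C@@]3(C)C(Cl)C(Cl)[C@@]3(CCC(C)=O)[C@@]2(C)CCCC(C)(C)[C@H]12 | intermediate
14 | cyclobutene ketone: 13 after loss of both chlorines, C14=C15 (not isolated) | C1=C(OC(C)=O)[C@@]3(C)C=C[C@@]3(CCC(C)=O)[C@@]2(C)CCCC(C)(C)[C@H]12 | intermediate
15 | tetracyclic hydroxy enol acetate: target skeleton with 13-hydroxyl and a 7-acetoxy-6-ene in place of the 6-acetoxy-7-ketone | C1=C(OC(C)=O)[C@@]2(C)C[C@H]3[C@@]2(CC[C@]3(C)O)[C@@]2(C)CCCC(C)(C)[C@H]12 | intermediate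
16 | epoxy acetate: 6α,7α-epoxide of 15 with 7β-acetoxy (not isolated) | [C@@H]14O[C@@]4(OC(C)=O)[C@@]2(C)C[C@H]3[C@@]2(CC[C@]3(C)O)[C@@]5(C)CCCC(C)(C)[C@H]15 | intermediate
17 | CNP0330581.1: 6β-acetoxy-13-hydroxy-7-oxo tetracycle | CC(=O)O[C@@H]1C(=O)[C@@]2(C)C[C@H]3[C@@]2(CC[C@]3(C)O)[C@@]2(C)CCCC(C)(C)[C@H]12 | target

## Count and risks

Total steps: 10. Longest linear sequence: 10 steps (from 1).

Steps most likely to fail:

Step 9. The C9 radical may be reduced before it adds to the enone; the resulting carbanion would expel chloride. Dechlorination may also run ahead of the conjugate addition, so that an allyl-type radical reacts at C15, and samarium alkoxides may take the acetyl group off the enol acetate. Fallback: the three events are separated and the radical is generated photochemically. From 11, a visible-light reductive decarboxylative Giese addition to 12 (Ru(bpy)3(PF6)2 cat., diethyl 2,6-dimethyl-1,4-dihydropyridine-3,5-dicarboxylate, i-Pr2NEt, CH2Cl2, blue light) should give dichloro ketone 13 as an isolated compound. Zinc dust in ethanol at 60 °C should then unmask cyclobutene ketone 14, and SmI2/HMPA/t-BuOH in THF should close ring D to 15, where the route is rejoined. This fallback makes no compound outside the list (F0).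

Step 6. Cycloaddition to the tetrasubstituted, doubly acceptor-substituted double bond of the free acid may be slow, with photodecarboxylation and energy transfer to the dichloroethylene competing, or closure may give a trans-fused ring. Fallback: the acid is masked before irradiation. From 7, benzylation (BnBr, K2CO3, DMF) should give benzyl 7-oxodrim-8-en-11-oate F1; irradiation with 8 as in step 6 should give the benzyl ester of the dichlorocyclobutane keto acid F2; hydrogenolysis (H2, Pd/C, EtOAc) should return 9.

Step 10. The acetoxy migration may leave the concerted path (ion-pair or acid-catalysed course with retention) or the axial acetate may epimerise, giving the 6α-acetate; the epoxy acetate may also hydrolyse. Fallback: the oxygen is brought in at the ketone level and the configuration set by hydride. From 15, methanolysis (K2CO3, MeOH) should give the 13-hydroxy 7-ketone F3. SeO2 in dioxane at 80 °C should oxidise C6 to the 6,7-dione F4 (in equilibrium with its Δ5 enol). NaBH4 in MeOH/CH2Cl2 at −78 °C should deliver hydride to the less hindered C6 carbonyl from the α-face to give the 6β-hydroxy 7-ketone F5. Ac2O/DMAP/pyridine should acetylate the secondary hydroxyl in preference to the tertiary one and give 17.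

## Further compounds

F0 | step 9 | none | none
F1 | step 6 | benzyl 7-oxodrim-8-en-11-oate | C1C(=O)C(C)=C(C(=O)OCc3ccccc3)[C@@]2(C)CCCC(C)(C)[C@H]12
F2 | step 6 | benzyl ester of the dichlorocyclobutane keto acid 9 | C1C(=O)[C@@]3(C)C(Cl)C(Cl)[C@@]3(C(=O)OCc4ccccc4)[C@@]2(C)CCCC(C)(C)[C@H]12
F3 | step 10 | 13-hydroxy 7-ketone (6-deacetoxy target) | C1C(=O)[C@@]2(C)C[C@H]3[C@@]2(CC[C@]3(C)O)[C@@]2(C)CCCC(C)(C)[C@H]12
F4 | step 10 | 13-hydroxy 6,7-dione | O=C1C(=O)[C@@]2(C)C[C@H]3[C@@]2(CC[C@]3(C)O)[C@@]2(C)CCCC(C)(C)[C@H]12
F5 | step 10 | 6β,13-dihydroxy 7-ketone | O[C@@H]1C(=O)[C@@]2(C)C[C@H]3[C@@]2(CC[C@]3(C)O)[C@@]2(C)CCCC(C)(C)[C@H]12
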